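A direct plan would oxidise the vinylic methyl group (C12) of (−)-β-caryophyllene A1 through the allylic alcohol A2 to the ring-trans enoic acid A3. It would then add A3 to the diene of trans-communic acid A4 in a thermal intermolecular Diels–Alder reaction. Its weakest steps would be:
- the allylic oxygenation A1→A2, because C12–H would have to react in preference to the allylic positions C3, C6, C7 and C9 while the strained E-olefin stayed intact;
- the cycloaddition, because the two diene substituents direct oppositely, a quaternary carbon would be made without a tether, and endo/exo and two facial choices would be left to chance;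
- the adjustment A2→A3, which would add operations but no complexity.

The target is a γ,δ-unsaturated acid with a quaternary α-carbon (C4), a stereogenic β-carbon (C12′) and the γ,δ-olefin (C13′=C14′) inside a six-membered ring: the retron of a ring-contracting lactone-enolate Claisen rearrangement. The route disconnects only C4–C12′, back to a δ-lactone in which C12 is already the carboxyl carbon and C5–C15′ already exists. One [3,3] shift would close the cyclohexene, create the quaternary centre and set C4 and C12′ from the reagent-controlled carbinol C14′ and the 12′E geometry. No C–H oxidation of caryophyllene and no cycloaddition would be needed; C12 is oxidised by way of the commercial epoxide, and the fragments are joined by a Michael addition.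

Key step: step 10

Remark (numbering): caryophyllane carbons are C1–C15 (C12 on C4, C13 the exocyclic methylene carbon on C8, C14/C15 on C11); labdane carbons are primed (C1′–C20′). The new ring of the target is C4–C5–C15′–C14′=C13′–C12′.
Remark (supply): (−)-β-caryophyllene oxide and trans-communic acid are taken as purchasable natural isolates.

Step 1
Reactants: 1 (−)-β-caryophyllene oxide
Product: 2 (1R,5R,9S)-caryophylla-4(12),8(13)-dien-5-ol
Conditions: LiN(i-Pr)2 (3 equiv), Et2O, 0 °C → reflux; H2O
Reagents that add atoms: none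
Why: Base-induced epoxide-to-allylic-alcohol isomerisation (syn β-elimination), known for this epoxide: the amide removes a proton from the unhindered C12 methyl group, C4–O breaks, and C5–O keeps its configuration.

Step 2
Reactants: 2 (1R,5R,9S)-caryophylla-4(12),8(13)-dien-5-ol
Product: 3 (1R,4S,5R,9S)-4,12-epoxycaryophyll-8(13)-en-5-ol
Conditions: VO(acac)2 (3 mol %), t-BuOOH (1.3 equiv), PhMe, 0 °C → rt
Reagents that add atoms: tert-butyl hydroperoxide, CC(C)(C)OO
Why: Hydroxyl-directed vanadium-catalysed epoxidation should oxidise only the allylic C4=C12 bond, and the erythro preference of 2-substituted allylic alcohols (C6 turned away from C3 in the vanadate ester) should deliver oxygen to the face of C4 that carried the epoxide oxygen in 1 (4S).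

Step 3
Reactants: 3 (1R,4S,5R,9S)-4,12-epoxycaryophyll-8(13)-en-5-ol
Product: 7 methyl (1R,4R,5R,9S)-4,5-dihydroxycaryophyll-8(13)-en-12-oate, via triol 4 (not isolated), via hydroxy aldehyde 5 (not isolated), via dihydroxy acid 6 (not isolated)
Conditions: KOH (2 M aq), DMSO, 70 °C; then 2,2,6,6-tetramethylpiperidine-1-oxyl (5 mol %), NaOCl (2 mol %), NaClO2 (2 equiv), MeCN/phosphate buffer pH 6.7, 35 °C; then MeI, KHCO3, DMF, rt
Reagents that add atoms: water, O (as hydroxide; oxygen at C12); sodium chlorite, [Na+].[O-]Cl=O (second carboxyl oxygen); iodomethane, CI (ester methyl)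
Why: SN2 opening of the spiro-epoxide by hydroxide at its primary carbon C12 leaves C4 and C5 untouched, the oxoammonium/chlorite oxidation should convert only the primary alcohol into the acid, and carboxylate alkylation gives the ester, so no stereocentre is formed or touched.

Step 4
Reactants: 7 methyl (1R,4R,5R,9S)-4,5-dihydroxycaryophyll-8(13)-en-12-oate
Product: 9 methyl (1R,4Z,9S)-caryophylla-4,8(13)-dien-12-oate (ring-trans olefin), via cyclic thiocarbonate 8 (not isolated)
Conditions: 1,1′-thiocarbonyldiimidazole (1.5 equiv), 4-(dimethylamino)pyridine (cat.), PhMe, 90 °C; then 1,3-dimethyl-2-phenyl-1,3,2-diazaphospholidine (3 equiv), THF, 40 °C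
Reagents that add atoms: none
Why: Corey–Winter olefination: the two C–O bonds of 7 are disposed as in the trans-epoxide 1, so the stereospecific syn-cycloelimination of the thiocarbonate should give only the ring-trans enoate, which is the classical way to strained trans-cycloalkenes.

Step 5
Reactants: 10 trans-communic acid
Product: 11 2-(trimethylsilyl)ethyl trans-communate
Conditions: Me3SiCH2CH2OH (1.5 equiv), PPh3, DIAD, THF, 0 °C → rt
Reagents that add atoms: 2-(trimethylsilyl)ethanol, C[Si](C)(C)CCO
Why: Mitsunobu esterification, in which the hindered C19′ carboxylate acts only as nucleophile towards the activated primary alcohol, installs an ester that survives amide bases, borane and alkoxide and falls to fluoride in step 10; no stereocentre is touched.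

Step 6
Reactants: 11 2-(trimethylsilyl)ethyl trans-communate
Product: 13 2-(trimethylsilyl)ethyl 12′-oxo-13′,14′,15′,16′-tetranorlabd-8′(17′)-en-19′-oate, via ozonide 12 (not isolated)
Conditions: O3 (1.0 equiv, metered), CH2Cl2, −78 °C; then PPh3, −78 °C → rt
Reagents that add atoms: ozone, [O-][O+]=O
Why: Ozonolysis with reductive work-up: with one equivalent of ozone the trisubstituted, most electron-rich C12′=C13′ bond should react before the vinyl group and the hindered exocyclic C8′=C17′ bond, and C9′ is not touched.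

Step 7
Reactants: 13 2-(trimethylsilyl)ethyl 12′-oxo-13′,14′,15′,16′-tetranorlabd-8′(17′)-en-19′-oate
Product: 14 2-(trimethylsilyl)ethyl (12′E)-14′-oxolabda-8′(17′),12′-dien-19′-oate
Conditions: Ph3P=C(CH3)C(O)CH3 (1.5 equiv), PhMe, 90 °C
Reagents that add atoms: 3-(triphenyl-λ5-phosphanylidene)butan-2-one, CC(=O)C(C)=P(c1ccccc1)(c1ccccc1)c1ccccc1
Why: Wittig olefination with a ketone-stabilised ylide should give the trisubstituted enone with the E geometry (C11′ trans to C14′) that step 10 translates into the C12′ configuration; no stereocentre is formed.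

Step 8
Reactants: 14 2-(trimethylsilyl)ethyl (12′E)-14′-oxolabda-8′(17′),12′-dien-19′-oate; 9 methyl (1R,4Z,9S)-caryophylla-4,8(13)-dien-12-oate
Product: 17 methyl (1R,5S,9S)-5-[(12′E)-14′-oxo-19′-(2-trimethylsilylethoxy)-19′-oxolabda-8′(17′),12′-dien-15′-yl]caryophyll-8(13)-en-12-oate (C4 epimers), via lithium dienolate 15 (not isolated), via lithium ester enolate 16 (not isolated)
Conditions: LiN(i-Pr)2 (1.05 equiv), THF, −78 °C, 14; then 9, −78 → −45 °C; AcOH, −78 °C
Reagents that add atoms: none
Why: Michael addition: the kinetic cross-conjugated enolate (C15′) of 14 should add to C5 of the strain-activated trans-cyclononene enoate from the exposed outer face of its predominant conformer, the face that bears the epoxide oxygen in 1 (5S), and protonation of 16 at −78 °C should forestall a second, intramolecular Michael addition; C4 is enolised again in step 10.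

Step 9
Reactants: 17 keto diester (C4 epimers)
Product: 19 (1R,5S,9S,14′R)-12,14′-olide (δ-lactone C12(=O)–O–C14′–C15′–C5–C4; C6 trans to the C13′ alkenyl group; 19′-[2-(trimethylsilyl)ethyl] ester; C4 epimers), via hydroxy diester 18 (not isolated)
Conditions: (S)-2-methyl-CBS-oxazaborolidine (0.2 equiv), catecholborane (1.5 equiv), PhMe, −78 °C; MeOH; then NaOMe (0.2 equiv), THF, 0 °C → rt
Reagents that add atoms: none
Why: CBS reduction, with the alkenyl group as the large substituent, should give the 14′R allylic alcohol under reagent control without touching esters or olefins, and alkoxide-catalysed lactonisation onto the C12 methyl ester closes the six-membered lactone in which the alkenyl group and C6 are trans.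

Step 10
Reactants: 19 (1R,5S,9S,14′R)-12,14′-olide
Product: 22 target diacid, via silyl ketene acetal 20 (not isolated), via trimethylsilyl ester 21 (not isolated)
Conditions: LiN(i-Pr)2 (1.3 equiv), Me3SiCl–Et3N (3 equiv), THF, −78 °C → rt, then 65 °C; Bu4NF (3 equiv), THF, rt; 0.5 M HCl
Reagents that add atoms: none
Why: LiN(i-Pr)2 removes the only α-proton (C4–H) and in situ silylation gives the endocyclic, geometrically fixed silyl ketene acetal 20, whose allyl vinyl ether unit C4=C12–O–C14′–C13′=C12′ undergoes a concerted suprafacial [3,3] shift (Ireland–Claisen rearrangement) to silyl ester 21, which fluoride cleaves together with the 2-(trimethylsilyl)ethyl ester. The closest known reaction type is the lactone-enolate Claisen ring contraction of 6-alkenyl-δ-valerolactones and 6-alkenyl-1,4-dioxan-2-ones to cyclohexene- and dihydropyran-carboxylic acids. The cyclohexene C4–C5–C15′–C14′=C13′–C12′ is closed by C4–C12′ bond formation with scission of C14′–O (six-membered lactone to six-membered carbocycle) through the boat-like transition state that the two-atom C5–C15′ tether enforces, which also makes the new C13′=C14′ bond cis as the ring requires. At C4, C12′ can reach only the lactone face that carries the pseudo-axial C14′ alkenyl group, and because C6 is trans to that group in 19 the carboxyl carbon C12 ends cis to C6 (4S, trans-fused six/nine system). At C12′, the boat places the substituent that is trans to C14′ in the 12′E olefin (C11′) over C3, so that it ends cis to the carboxyl group (12′R). The step needs the 4,6-trans lactone (the cis isomer would have to hold the alkenyl group and C6 axial on the same face) and a single enolisable position, which step 9 and the structure of 19 secure.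

Compound list
1 | (−)-β-caryophyllene oxide; (1R,4R,5R,9S)-4,5-epoxycaryophyll-8(13)-ene | C=C1CC[C@H]3O[C@]3(C)CC[C@@H]2[C@@H]1CC2(C)C | starting material
2 | (1R,5R,9S)-caryophylla-4(12),8(13)-dien-5-ol | C=C1CC[C@@H](O)C(=C)CC[C@@H]2[C@@H]1CC2(C)C | intermediate
3 | (1R,4S,5R,9S)-4,12-epoxycaryophyll-8(13)-en-5-ol (spiro-oxirane at C4; C4–O oriented as in 1) | C=C1CC[C@@H](O)[C@@]3(CO3)CC[C@@H]2[C@@H]1CC2(C)C | intermediate
4 | (1R,4S,5R,9S)-caryophyll-8(13)-ene-4,5,12-triol (in-flask species) | C=C1CC[C@@H](O)[C@@](O)(CO)CC[C@@H]2[C@@H]1CC2(C)C | intermediate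
5 | (1R,4R,5R,9S)-4,5-dihydroxycaryophyll-8(13)-en-12-al (in-flask species) | C=C1CC[C@@H](O)[C@@](O)(C=O)CC[C@@H]2[C@@H]1CC2(C)C | intermediate
6 | (1R,4R,5R,9S)-4,5-dihydroxycaryophyll-8(13)-en-12-oic acid (crude, in-flask species) | C=C1CC[C@@H](O)[C@@](O)(C(=O)O)CC[C@@H]2[C@@H]1CC2(C)C | intermediate
7 | methyl (1R,4R,5R,9S)-4,5-dihydroxycaryophyll-8(13)-en-12-oate (C4–O and C5–O oriented as the epoxide bonds of 1) | C=C1CC[C@@H](O)[C@@](O)(C(=O)OC)CC[C@@H]2[C@@H]1CC2(C)C | intermediate
8 | cyclic 4,5-O-thiocarbonate of 7, (1R,4R,5R,9S) (in-flask species) | C=C1CC[C@H]3OC(=S)O[C@]3(C(=O)OC)CC[C@@H]2[C@@H]1CC2(C)C | intermediate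
9 | methyl (1R,4Z,9S)-caryophylla-4,8(13)-dien-12-oate; ring-trans C4=C5 as in β-caryophyllene | C=C1CC/C=C(\C(=O)OC)/CC[C@@H]2[C@@H]1CC2(C)C | intermediate
10 | trans-communic acid; (4′S,5′R,9′S,10′R)-labda-8′(17′),12′E,14′-trien-19′-oic acid | C=C/C(C)=C/C[C@H]1C(=C)CC[C@@H]2[C@]1(C)CCC[C@]2(C)C(=O)O | starting material
11 | 2-(trimethylsilyl)ethyl trans-communate | C=C/C(C)=C/C[C@H]1C(=C)CC[C@@H]2[C@]1(C)CCC[C@]2(C)C(=O)OCC[Si](C)(C)C | intermediate
12 | 1,2,4-trioxolane (ozonide) of the C12′=C13′ bond of 11 (diastereomers at the trioxolane carbons; in-flask species) | C=CC1(C)OOC(C[C@H]2C(=C)CC[C@@H]3[C@]2(C)CCC[C@]3(C)C(=O)OCC[Si](C)(C)C)O1 | intermediate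
13 | 2-(trimethylsilyl)ethyl (4′S,5′R,9′S,10′R)-12′-oxo-13′,14′,15′,16′-tetranorlabd-8′(17′)-en-19′-oate | O=CC[C@H]1C(=C)CC[C@@H]2[C@]1(C)CCC[C@]2(C)C(=O)OCC[Si](C)(C)C | intermediate
14 | 2-(trimethylsilyl)ethyl (12′E)-14′-oxolabda-8′(17′),12′-dien-19′-oate (methyl enone; C15′ is the ketone methyl) | CC(=O)/C(C)=C/C[C@H]1C(=C)CC[C@@H]2[C@]1(C)CCC[C@]2(C)C(=O)OCC[Si](C)(C)C | intermediate
15 | lithium 14′(15′),12′-dienolate of 14 (in-flask species) | C=C(O[Li])/C(C)=C/C[C@H]1C(=C)CC[C@@H]2[C@]1(C)CCC[C@]2(C)C(=O)OCC[Si](C)(C)C | intermediate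
16 | lithium ester enolate (C4=C12) of 17, (5S) (in-flask species) | C=C1CC[C@@H](CC(=O)/C(C)=C/C[C@H]3C(=C)CC[C@@H]4[C@]3(C)CCC[C@]4(C)C(=O)OCC[Si](C)(C)C)C(=C(OC)O[Li])CC[C@@H]2[C@@H]1CC2(C)C | intermediate
17 | keto diester with the C5–C15′ bond: methyl (1R,5S,9S)-5-[(12′E)-14′-oxolabda-8′(17′),12′-dien-15′-yl]caryophyll-8(13)-en-12-oate, 19′-[2-(trimethylsilyl)ethyl] ester; C4 epimers | C=C1CC[C@@H](CC(=O)/C(C)=C/C[C@H]3C(=C)CC[C@@H]4[C@]3(C)CCC[C@]4(C)C(=O)OCC[Si](C)(C)C)C(C(=O)OC)CC[C@@H]2[C@@H]1CC2(C)C | intermediate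
18 | (14′R)-14′-hydroxy diester from 17, (1R,5S,9S,14′R); C4 epimers (in-flask species) | C=C1CC[C@@H](C[C@@H](O)/C(C)=C/C[C@H]3C(=C)CC[C@@H]4[C@]3(C)CCC[C@]4(C)C(=O)OCC[Si](C)(C)C)C(C(=O)OC)CC[C@@H]2[C@@H]1CC2(C)C | intermediate
19 | (1R,5S,9S,14′R)-12,14′-olide: δ-lactone C12(=O)–O–C14′–C15′–C5–C4 fused at C4–C5, (12′E)-alkenyl group on C14′ trans to C6, 19′-[2-(trimethylsilyl)ethyl] ester; C4 epimers | C=C1CC[C@H]5C[C@H](/C(C)=C/C[C@H]3C(=C)CC[C@@H]4[C@]3(C)CCC[C@]4(C)C(=O)OCC[Si](C)(C)C)OC(=O)C5CC[C@@H]2[C@@H]1CC2(C)C | intermediate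
20 | trimethylsilyl ketene acetal of 19 (C4=C12, endocyclic in the lactone; in-flask species) | C=C1CC[C@H]5C[C@H](/C(C)=C/C[C@H]3C(=C)CC[C@@H]4[C@]3(C)CCC[C@]4(C)C(=O)OCC[Si](C)(C)C)OC(O[Si](C)(C)C)=C5CC[C@@H]2[C@@H]1CC2(C)C | intermediate
21 | 12-trimethylsilyl 19′-[2-(trimethylsilyl)ethyl] diester of 22 (in-flask species) | C=C1CC[C@H]2CC=C(C)[C@@H](C[C@H]3C(=C)CC[C@@H]4[C@]3(C)CCC[C@]4(C)C(=O)OCC[Si](C)(C)C)[C@]2(C(=O)O[Si](C)(C)C)CC[C@@H]2[C@@H]1CC2(C)C | intermediate
22 | target C35 diacid: cyclohexene C4–C5–C15′–C14′=C13′–C12′ fused at caryophyllane C4/C5, 12-oic and 19′-oic acids, 8(13)- and 8′(17′)-methylenes; caryophyllane 1R,4S,5S,9S, labdane 4′S,5′R,9′S,10′R,12′R | C=C1CC[C@H]2CC=C(C)[C@@H](C[C@H]3C(=C)CC[C@@H]4[C@]3(C)CCC[C@]4(C)C(=O)O)[C@]2(C(=O)O)CC[C@@H]2[C@@H]1CC2(C)C | target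

Total step count: 10. Longest linear sequence: 7 steps (1 → 22 through steps 1–4 and 8–10).

Steps most likely to fail, with fallbacks

Step 8 (Michael addition). The enolate may attack both faces of the enoate, whose two planar-chiral conformers interconvert; it may transfer a proton instead of adding to the α-substituted acceptor; or the first adduct may add a second time onto the enone. Fallback, an auxiliary-controlled azaenolate Michael addition: setting out from 14, condensation with (S)-1-amino-2-(methoxymethyl)pyrrolidine (neat, 60 °C) would give the SAMP hydrazone of 14 F1. Its lithium azaenolate (LiN(i-Pr)2, THF, −78 °C) would add to 9; the auxiliary (or its enantiomer, whichever is matched with the outer-face preference) would reinforce the facial choice at C5, and the softer, less basic nucleophile would suppress proton transfer and the second addition. This would give the SAMP hydrazone of 17 F2, and hydrolysis with aqueous oxalic acid/Et2O would come back to the route at 17.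

Step 10 (key Claisen ring contraction). Deprotonation of the hindered C4–H may be slow, C-silylation may compete, or the boat-like rearrangement that makes the quaternary carbon may be sluggish enough for desilylation or allylic ionisation to compete. Fallback, a stepwise ionic ring closure by zerovalent-palladium-catalysed allylic alkylation: setting out from 17, the CBS reduction of step 9 quenched with methyl chloroformate/pyridine instead of NaOMe would give the 14′-O-methoxycarbonyl derivative of 18 F3. LiN(SiMe3)2 and Pd(PPh3)4 (THF, −78 °C → rt) would generate the C4 ester enolate and the π-allyl complex. Ring closure at C12′ is the only mode that gives a six-membered ring; ionisation and attack both occur anti to the metal, so the course is overall the same suprafacial one as the [3,3] shift. It would give the 12-methyl 19′-[2-(trimethylsilyl)ethyl] diester of 22 F4, whose relative configuration at C4/C12′ would have to be confirmed. LiI in pyridine (reflux) would cleave the methyl ester to the 19′-[2-(trimethylsilyl)ethyl] monoester of 22 F5, and Bu4NF (THF, rt) would come back to the route at 22.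

Step 4 (Corey–Winter olefination). Thiocarbonate formation at the tertiary C4 hydroxyl may be incomplete, or the strained ring-trans enoate may isomerise to the ring-cis isomer during the cycloelimination. Fallback, epoxide deoxygenation with inversion of olefin geometry: setting out from 7, Mitsunobu cyclodehydration (PPh3, DIAD, THF), in which the C4 alkoxide displaces the activated C5 oxygen with inversion, would give the ring-cis glycidic ester methyl (1R,4R,5S,9S)-4,5-epoxycaryophyll-8(13)-en-12-oate F6. LiPPh2 (THF, −78 → 0 °C) would open it at C5, the only oxirane carbon that is not quaternary, with a second inversion to the β-hydroxy phosphine F7. MeI would then give the phosphonium betaine F8, whose syn-elimination of the phosphine oxide would come back to the route at 9 with the ring-trans geometry.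

Further compounds
F1 | step 8 | SAMP hydrazone of 14 (C14′=N–N; (S)-2-(methoxymethyl)pyrrolidin-1-yl) | CC(=NN1CCC[C@H]1COC)/C(C)=C/C[C@H]2C(=C)CC[C@@H]3[C@]2(C)CCC[C@]3(C)C(=O)OCC[Si](C)(C)C
F2 | step 8 | SAMP hydrazone of 17, (5S); C4 epimers | C=C1CC[C@@H](CC(=NN5CCC[C@H]5COC)/C(C)=C/C[C@H]3C(=C)CC[C@@H]4[C@]3(C)CCC[C@]4(C)C(=O)OCC[Si](C)(C)C)C(C(=O)OC)CC[C@@H]2[C@@H]1CC2(C)C
F3 | step 10 | 14′-O-methoxycarbonyl derivative (allylic methyl carbonate) of 18, (5S,14′R) | C=C1CC[C@@H](C[C@@H](OC(=O)OC)/C(C)=C/C[C@H]3C(=C)CC[C@@H]4[C@]3(C)CCC[C@]4(C)C(=O)OCC[Si](C)(C)C)C(C(=O)OC)CC[C@@H]2[C@@H]1CC2(C)C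
F4 | step 10 | 12-methyl 19′-[2-(trimethylsilyl)ethyl] diester of 22 | C=C1CC[C@H]2CC=C(C)[C@@H](C[C@H]3C(=C)CC[C@@H]4[C@]3(C)CCC[C@]4(C)C(=O)OCC[Si](C)(C)C)[C@]2(C(=O)OC)CC[C@@H]2[C@@H]1CC2(C)C
F5 | step 10 | 19′-[2-(trimethylsilyl)ethyl] monoester of 22 (free 12-oic acid) | C=C1CC[C@H]2CC=C(C)[C@@H](C[C@H]3C(=C)CC[C@@H]4[C@]3(C)CCC[C@]4(C)C(=O)OCC[Si](C)(C)C)[C@]2(C(=O)O)CC[C@@H]2[C@@H]1CC2(C)C
F6 | step 4 | methyl (1R,4R,5S,9S)-4,5-epoxycaryophyll-8(13)-en-12-oate (ring-cis glycidic ester) | C=C1CC[C@@H]3O[C@]3(C(=O)OC)CC[C@@H]2[C@@H]1CC2(C)C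
F7 | step 4 | methyl 5-(diphenylphosphanyl)-4-hydroxycaryophyll-8(13)-en-12-oate (P in the position of the C5 oxygen of 7) | C=C1CC[C@@H](P(c3ccccc3)c3ccccc3)[C@@](O)(C(=O)OC)CC[C@@H]2[C@@H]1CC2(C)C
F8 | step 4 | methyl(diphenyl)phosphonium betaine from F7 | C=C1CC[C@@H]([P+](C)(c3ccccc3)c3ccccc3)[C@@]([O-])(C(=O)OC)CC[C@@H]2[C@@H]1CC2(C)C
A1 | direct plan | (−)-β-caryophyllene | C=C1CC/C=C(\C)/CC[C@@H]2[C@@H]1CC2(C)C
A2 | direct plan | 12-hydroxy-β-caryophyllene (ring-trans allylic alcohol) | C=C1CC/C=C(\CO)/CC[C@@H]2[C@@H]1CC2(C)C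
A3 | direct plan | β-caryophyllen-12-oic acid (ring-trans enoic acid) | C=C1CC/C=C(\C(=O)O)/CC[C@@H]2[C@@H]1CC2(C)C
A4 | direct plan | trans-communic acid | C=C/C(C)=C/C[C@H]1C(=C)CC[C@@H]2[C@]1(C)CCC[C@]2(C)C(=O)O
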